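**Retrosynthetic overview**

1. Target ⇐ acidolysis of two tert-butyl groups ⇐ oxazaborolidine-controlled reduction of the C5 ketone of a fully substituted epoxyquinone (sets the carbinol).
2. Epoxyquinone ⇐ Stille coupling at the vinylic C3–Br (heptenyl) and cross-metathesis of a C1-allyl group with tert-butyl methacrylate (enoate arm).
3. Key disconnection: the C1–CH2 bond at the quaternary oxirane carbon, made by tin-mediated radical allylation of a tertiary bromo-oxirane through an α-keto oxiranyl radical; the cis ring fusion fixes the new quaternary centre.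
4. Bromo-oxirane ⇐ enantioselective nucleophilic epoxidation of 2,6-dibromo-3-(tert-butoxymethyl)benzoquinone ⇐ radical decarboxylative C–H alkoxymethylation of symmetric 2,6-dibromobenzoquinone ⇐ phenol.
5. Ring order: the carbocycle (ring A) is carried through from phenol; the oxirane (ring B) is the only ring formed, in step 4.

Assumption: the target is made exactly as drawn, (1S,5R,6S) with the C5 hydroxyl anti to the oxirane oxygen, both alkenes E, free acid; bicyclic locants follow 7-oxabicyclo[4.1.0]hept-3-ene numbering (C1 quaternary oxirane carbon, C2 ketone, C3 heptenyl carbon, C4 hydroxymethyl carbon, C5 carbinol, C6 oxirane CH).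

**Route**

Step 1
Reactants: 1 phenol
Product: 2 2,4,6-tribromophenol
Conditions: Br2 (3.1 equiv), H2O, 20 °C
Reagents that add atoms: bromine, BrBr
Why: Electrophilic aromatic bromination, in which the hydroxyl group activates exactly the two ortho positions and the para position, so the reaction stops at the tribromide, which precipitates from water.

Step 2
Reactants: 2 2,4,6-tribromophenol
Product: 3 2,6-dibromocyclohexa-2,5-diene-1,4-dione (2,6-dibromo-1,4-benzoquinone)
Conditions: fuming HNO3, AcOH, 0 °C to 20 °C
Reagents that add atoms: nitric acid, O[N+](=O)[O-]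
Why: Oxidative dearomatisation of a 2,4,6-trihalophenol, in which ipso-nitration at the para carbon, nitro-to-nitrite rearrangement and loss of nitrosyl bromide unmask the second quinone carbonyl and leave the two bromines on the carbons flanking one carbonyl.

Step 3
Reactants: 3 2,6-dibromocyclohexa-2,5-diene-1,4-dione; 4 tert-butoxyacetic acid
Product: 6 2,6-dibromo-3-(tert-butoxymethyl)cyclohexa-2,5-diene-1,4-dione, via tert-butoxymethyl radical 5 (not isolated)
Conditions: 4 (1.0 equiv) added over 1 h to 3 (1.5 equiv), AgNO3 (0.2 equiv), (NH4)2S2O8 (1.5 equiv), MeCN/H2O 1:1, 65 °C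
Reagents that add atoms: none
Why: Jacobsen–Torssell (Minisci-type) radical C–H alkylation, in which silver-catalysed persulfate decarboxylation of 4 gives the nucleophilic α-alkoxy radical 5 that adds to one of the two symmetry-equivalent unsubstituted carbons of electron-poor quinone 3 (so no regiochemical question arises) and the adduct is re-oxidised to the quinone, the excess of 3 suppressing a second alkylation.

Step 4
Reactants: 6 2,6-dibromo-3-(tert-butoxymethyl)cyclohexa-2,5-diene-1,4-dione
Product: 7 (1R,6S)-1,3-dibromo-4-(tert-butoxymethyl)-7-oxabicyclo[4.1.0]hept-3-ene-2,5-dione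
Conditions: tBuOOH (1.3 equiv), N-benzylquinidinium or N-benzylquininium chloride (10 mol %, the pseudo-enantiomer that delivers 7), 0.1 M aq NaOH (0.2 equiv), toluene, 0 °C
Reagents that add atoms: tert-butyl hydroperoxide, CC(C)(C)OO
Why: Proposed new method: a Weitz–Scheffer nucleophilic epoxidation under chiral ion-pair (phase-transfer) control, in which the ammonium-bound tert-butylperoxide adds to the only unsubstituted enone β-carbon (the other ring alkene is tetrasubstituted), the α-bromo enolate closes onto the O–O bond, and the catalyst selects the ring face so that C6 becomes S and, through the forced cis fusion, the bromine-bearing C1 becomes R (the pseudo-enantiomer that does so is chosen by trial); the closest known reaction types are the cinchona-ammonium-catalysed epoxidation of 2-substituted 1,4-naphthoquinones and the non-asymmetric epoxidation of 2-halo-1,4-naphthoquinones to 2-halo epoxides.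

Step 5
Reactants: 7 (1R,6S)-1,3-dibromo-4-(tert-butoxymethyl)-7-oxabicyclo[4.1.0]hept-3-ene-2,5-dione
Product: 9 (1S,6R)-3-bromo-4-(tert-butoxymethyl)-1-(prop-2-en-1-yl)-7-oxabicyclo[4.1.0]hept-3-ene-2,5-dione, via oxiranyl radical 8 (not isolated)
Conditions: allylSnBu3 (5 equiv), Et3B (0.3 equiv), air (slow syringe addition), toluene, −78 °C
Reagents that add atoms: allyltributylstannane, C=CC[Sn](CCCC)(CCCC)CCCC
Why: Proposed new method: a Keck radical allylation at an oxirane carbon, the key C–C bond formation, in which bromine abstraction from the tertiary α-keto C–Br of 7 by the tributylstannyl radical gives the pyramidal α-keto oxiranyl radical 8, which at −78 °C should be trapped by the allylstannane (SH2' with loss of the stannyl radical) faster than it ring-opens, and because the three-membered ring can only remain cis-fused the new bond must form anti to the oxirane oxygen, so the quaternary centre (1S) is relayed from C6 with no external control while the vinylic C3–Br is left untouched; the closest known reaction types are Keck allylation of α-bromo ketones and cyclisations of oxiranyl radicals generated from glycidic acid thiohydroxamate esters.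

Step 6
Reactants: 9 (1S,6R)-3-bromo-4-(tert-butoxymethyl)-1-(prop-2-en-1-yl)-7-oxabicyclo[4.1.0]hept-3-ene-2,5-dione; 10 tert-butyl 2-methylprop-2-enoate (tert-butyl methacrylate)
Product: 11 tert-butyl (2E)-4-[(1S,6R)-3-bromo-4-(tert-butoxymethyl)-2,5-dioxo-7-oxabicyclo[4.1.0]hept-3-en-1-yl]-2-methylbut-2-enoate
Conditions: 10 (10 equiv), second-generation Hoveyda–Grubbs catalyst RuCl2(H2IMes)(=CH-C6H4-2-OiPr) (5 mol %), CH2Cl2, 40 °C
Reagents that add atoms: none
Why: Olefin cross-metathesis between the monosubstituted allyl terminus and a 1,1-disubstituted acrylate that does not homodimerise, giving the trisubstituted enoate as the thermodynamically favoured E isomer while the tetrasubstituted, electron-poor bromo-enedione alkene is inert to the ruthenium carbene.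

Step 7
Reactants: 11 tert-butyl (2E)-4-[(1S,6R)-3-bromo-4-(tert-butoxymethyl)-2,5-dioxo-7-oxabicyclo[4.1.0]hept-3-en-1-yl]-2-methylbut-2-enoate; 12 hept-1-yne
Product: 14 tert-butyl (2E)-4-[(1S,6R)-4-(tert-butoxymethyl)-3-[(1E)-hept-1-en-1-yl]-2,5-dioxo-7-oxabicyclo[4.1.0]hept-3-en-1-yl]-2-methylbut-2-enoate, via (E)-tributyl(hept-1-en-1-yl)stannane 13 (not isolated)
Conditions: 12 (1.55 equiv), Bu3SnH (1.5 equiv), Pd2(dba)3 (1 mol %), Cy3P·HBF4 (4 mol %), iPr2NEt (8 mol %), CH2Cl2, 0 °C; then 11 (1.0 equiv), Pd2(dba)3 (2.5 mol %), AsPh3 (20 mol %), DMF, 45 °C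
Reagents that add atoms: none
Why: Palladium-catalysed syn-hydrostannation of the terminal alkyne (the bulky phosphine gives the linear E-vinylstannane 13, and the slight excess of alkyne consumes all tin hydride) followed in the same flask by Stille coupling at the doubly activated vinylic C3–Br, both events being stereospecific so the (E)-heptenyl geometry is fixed, under neutral conditions that spare the oxirane, the enedione and the esters.

Step 8
Reactants: 14 tert-butyl (2E)-4-[(1S,6R)-4-(tert-butoxymethyl)-3-[(1E)-hept-1-en-1-yl]-2,5-dioxo-7-oxabicyclo[4.1.0]hept-3-en-1-yl]-2-methylbut-2-enoate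
Product: 15 tert-butyl (2E)-4-[(1S,5R,6S)-4-(tert-butoxymethyl)-3-[(1E)-hept-1-en-1-yl]-5-hydroxy-2-oxo-7-oxabicyclo[4.1.0]hept-3-en-1-yl]-2-methylbut-2-enoate
Conditions: (R)-2-methyl-CBS-oxazaborolidine (30 mol %), catecholborane (1.6 equiv), toluene/CH2Cl2, −78 °C; MeOH, then pH 7 buffer
Reagents that add atoms: none
Why: Corey–Bakshi–Shibata reduction, in which the C5 carbonyl (oxirane CH as the small group, substituted alkene carbon as the large group) binds the catalyst whereas the C2 carbonyl between quaternary C1 and the heptenyl-bearing C3 is too hindered, and the (R)-catalyst delivers hydride to the face syn to the oxirane oxygen to give the (5R) alcohol anti to the epoxide by reagent control, so that any (1R,6S) material left from step 4 becomes the syn diastereomer and is removed by chromatography.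

Step 9
Reactants: 15 tert-butyl (2E)-4-[(1S,5R,6S)-4-(tert-butoxymethyl)-3-[(1E)-hept-1-en-1-yl]-5-hydroxy-2-oxo-7-oxabicyclo[4.1.0]hept-3-en-1-yl]-2-methylbut-2-enoate
Product: 16 (2E)-4-[(1S,5R,6S)-3-[(1E)-hept-1-en-1-yl]-5-hydroxy-4-(hydroxymethyl)-2-oxo-7-oxabicyclo[4.1.0]hept-3-en-1-yl]-2-methylbut-2-enoic acid (target)
Conditions: CF3CO2H/CH2Cl2 1:3, 0 °C to 20 °C
Reagents that add atoms: none
Why: Acidolysis (E1 loss of the tert-butyl cation as isobutene) cleaves the tert-butyl ester and the primary tert-butyl ether in one operation, the oxirane being deactivated toward acid opening by the adjacent carbonyl and no stereocentre being touched.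

**Compound list**

1 | phenol | Oc1ccccc1 | starting material
2 | 2,4,6-tribromophenol | Oc1c(Br)cc(Br)cc1Br | intermediate
3 | 2,6-dibromocyclohexa-2,5-diene-1,4-dione | O=C1C=C(Br)C(=O)C(Br)=C1 | intermediate
4 | tert-butoxyacetic acid | CC(C)(C)OCC(=O)O | starting material
5 | tert-butoxymethyl radical | [CH2]OC(C)(C)C | intermediate
6 | 2,6-dibromo-3-(tert-butoxymethyl)cyclohexa-2,5-diene-1,4-dione | O=C1C(Br)=C(COC(C)(C)C)C(=O)C=C1Br | intermediate
7 | (1R,6S)-1,3-dibromo-4-(tert-butoxymethyl)-7-oxabicyclo[4.1.0]hept-3-ene-2,5-dione | BrC1=C(COC(C)(C)C)C(=O)[C@@H]2O[C@]2(Br)C1=O | intermediate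
8 | (6R)-3-bromo-4-(tert-butoxymethyl)-2,5-dioxo-7-oxabicyclo[4.1.0]hept-3-en-1-yl radical (oxiranyl radical) | BrC1=C(COC(C)(C)C)C(=O)[C@@H]2O[C]2C1=O | intermediate
9 | (1S,6R)-3-bromo-4-(tert-butoxymethyl)-1-(prop-2-en-1-yl)-7-oxabicyclo[4.1.0]hept-3-ene-2,5-dione | BrC1=C(COC(C)(C)C)C(=O)[C@@H]2O[C@]2(CC=C)C1=O | intermediate
10 | tert-butyl 2-methylprop-2-enoate | CC(=C)C(=O)OC(C)(C)C | starting material
11 | tert-butyl (2E)-4-[(1S,6R)-3-bromo-4-(tert-butoxymethyl)-2,5-dioxo-7-oxabicyclo[4.1.0]hept-3-en-1-yl]-2-methylbut-2-enoate | BrC1=C(COC(C)(C)C)C(=O)[C@@H]2O[C@]2(C/C=C(\C)C(=O)OC(C)(C)C)C1=O | intermediate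
12 | hept-1-yne | CCCCCC#C | starting material
13 | (E)-tributyl(hept-1-en-1-yl)stannane | CCCCC/C=C/[Sn](CCCC)(CCCC)CCCC | intermediate
14 | tert-butyl (2E)-4-[(1S,6R)-4-(tert-butoxymethyl)-3-[(1E)-hept-1-en-1-yl]-2,5-dioxo-7-oxabicyclo[4.1.0]hept-3-en-1-yl]-2-methylbut-2-enoate | CCCCC/C=C/C1=C(COC(C)(C)C)C(=O)[C@@H]2O[C@]2(C/C=C(\C)C(=O)OC(C)(C)C)C1=O | intermediate
15 | tert-butyl (2E)-4-[(1S,5R,6S)-4-(tert-butoxymethyl)-3-[(1E)-hept-1-en-1-yl]-5-hydroxy-2-oxo-7-oxabicyclo[4.1.0]hept-3-en-1-yl]-2-methylbut-2-enoate | CCCCC/C=C/C1=C(COC(C)(C)C)[C@@H](O)[C@@H]2O[C@]2(C/C=C(\C)C(=O)OC(C)(C)C)C1=O | intermediate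
16 | (2E)-4-[(1S,5R,6S)-3-[(1E)-hept-1-en-1-yl]-5-hydroxy-4-(hydroxymethyl)-2-oxo-7-oxabicyclo[4.1.0]hept-3-en-1-yl]-2-methylbut-2-enoic acid | CCCCC/C=C/C1=C(CO)[C@@H](O)[C@@H]2O[C@]2(C/C=C(\C)C(=O)O)C1=O | target

**Step count**

Total step count: 9.
Longest linear sequence: 9 (phenol 1 to target 16; 4, 10 and 12 enter as purchased materials).

**Three steps most likely to fail**

Step 5 (radical allylation). The risk is that radical 8 ring-opens to an α-keto radical, or that stannyl or ethyl radicals add to the enedione, before allyl transfer. The fallback sets out from 6 and comes back at 9. It makes the same C–C bond before the oxirane exists: palladium-catalysed Stille allylation of quinone 6 with allylSnBu3 (Pd2(dba)3, AsPh3, toluene, 40 °C) should occur at the less hindered C6–Br, because the C2–Br is flanked by the tert-butoxymethyl group, and gives 2-bromo-3-(tert-butoxymethyl)-6-(prop-2-en-1-yl)cyclohexa-2,5-diene-1,4-dione F1. The chiral-ammonium/tBuOOH epoxidation of step 4, with the catalyst pseudo-enantiomer that delivers the (1S,6R) epoxide from F1, then attacks its only trisubstituted enone alkene and gives 9 directly.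

Step 4 (enantioselective epoxidation). The risks are low enantioselectivity and displacement of a vinylic bromide by the peroxide. The fallback sets out from 6 and comes back at 7. It replaces asymmetric catalysis by resolution: racemic Weitz–Scheffer epoxidation (aq NaOCl, 1,4-dioxane, 0 °C) gives 7 together with its enantiomer (1S,6R)-1,3-dibromo-4-(tert-butoxymethyl)-7-oxabicyclo[4.1.0]hept-3-ene-2,5-dione F2. The two are separated by preparative chromatography on a chiral stationary phase (amylose carbamate), and 7 re-enters step 5.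

Step 8 (carbonyl reduction). The risks are that the oxirane biases hydride to the opposite face (mismatch with the catalyst) or that the C2 carbonyl competes.

**Further compounds**

F1 | step 5 | 2-bromo-3-(tert-butoxymethyl)-6-(prop-2-en-1-yl)cyclohexa-2,5-diene-1,4-dione | O=C1C(Br)=C(COC(C)(C)C)C(=O)C=C1CC=C
F2 | step 4 | (1S,6R)-1,3-dibromo-4-(tert-butoxymethyl)-7-oxabicyclo[4.1.0]hept-3-ene-2,5-dione | BrC1=C(COC(C)(C)C)C(=O)[C@H]2O[C@@]2(Br)C1=O
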